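**Plan**

- Chromenone numbering is used for the target. Retrosynthetically, the C5–O silyl ether and the C2=C3 unsaturation are taken back first, then C2–C3 and O1–C8a are cut together, then C4–C4a (acetyl onto the carbocycle), and last the C5–H bond (ketone reduction).
- Enabling feature: O1, C2 and the whole C17 side chain are the carbonyl oxygen, carbonyl carbon and tail of (Z)-octadec-13-enal. C3, C4, C4a and C8a form a 1-methoxy-3-silyloxy diene whose C4a=C8a bond lies in the six-membered carbocycle.
- Forward: the carbocycle is bought as 3-methoxycyclohex-2-enone and is iodinated, reduced, silylated and acetylated. The methyl ketone becomes the silyloxy diene, and the aldehyde cyclocondensation then closes the oxygen ring and joins the chain in one operation. Dehydrogenation to the 4-pyranone and desilylation finish the route.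
- Stereochemistry: C5 (S) comes from an oxazaborolidine-catalysed borane reduction. The Z-alkene is bought with the aldehyde and never meets an olefination. C2 is a transient centre that is erased.

Key step: step 6

Assumption: (Z)-octadec-13-enal 11 is taken as a purchasable pheromone component of defined Z geometry, and the oxazaborolidine reduction of 2 is taken to follow the usual model in which the substituted alkene arm is the large group.

**Route**

Step 1
Reactants: 1 3-methoxycyclohex-2-en-1-one
Product: 2 2-iodo-3-methoxycyclohex-2-en-1-one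
Conditions: NIS, MeCN, 0 °C → rt, dark
Reagents that add atoms: N-iodosuccinimide, O=C1CCC(=O)N1I
Why: C2 of the vinylogous ester is an enol-ether-type nucleophilic carbon, so N-iodosuccinimide iodinates it and proton loss restores the push–pull enone (electrophilic α-halogenation of a β-alkoxy enone).

Step 2
Reactants: 2 2-iodo-3-methoxycyclohex-2-en-1-one
Product: 3 (1S)-2-iodo-3-methoxycyclohex-2-en-1-ol
Conditions: (R)-2-methyl-CBS-oxazaborolidine [(3aR)-1-methyl-3,3-diphenyltetrahydro-1H,3H-pyrrolo[1,2-c][1,3,2]oxazaborole, C18H20BNO] (20 mol%), BH3·SMe2, THF, –30 °C; MeOH, then aq NaHCO3; Et3N-deactivated silica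
Reagents that add atoms: none
Why: Corey–Bakshi–Shibata reduction, in which the oxazaborolidine binds the carbonyl oxygen anti to the bulky iodo(methoxy)alkene arm and delivers hydride from coordinated borane to the Re face, setting the (S)-carbinol centre that becomes C5 of the target, while the non-acidic work-up keeps the 3-alkoxy allylic alcohol from ionising.

Step 3
Reactants: 3 (1S)-2-iodo-3-methoxycyclohex-2-en-1-ol
Product: 4 tert-butyl{[(1S)-2-iodo-3-methoxycyclohex-2-en-1-yl]oxy}dimethylsilane
Conditions: TBSCl, imidazole, DMF, 0 °C → rt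
Reagents that add atoms: tert-butyldimethylsilyl chloride, CC(C)(C)[Si](C)(C)Cl
Why: Imidazole-promoted silylation of a secondary allylic alcohol runs under basic conditions and touches neither the enol ether nor the stereocentre (standard TBS protection).

Step 4
Reactants: 4 tert-butyl{[(1S)-2-iodo-3-methoxycyclohex-2-en-1-yl]oxy}dimethylsilane; 5 N-methoxy-N-methylacetamide
Product: 8 1-[(6S)-6-{[tert-butyl(dimethyl)silyl]oxy}-2-methoxycyclohex-1-en-1-yl]ethan-1-one, via vinyllithium 6 (not isolated), via lithium hemiaminal adduct 7 (not isolated)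
Conditions: t-BuLi (2.1 equiv), Et2O, –78 °C; then 5, –78 → –20 °C; aq NH4Cl
Reagents that add atoms: none
Why: Iodine–lithium exchange on the vinyl iodide is fast at –78 °C, the vinyllithium cannot eliminate within a six-membered ring, and it adds once to the Weinreb amide to give a chelated adduct that releases the methyl ketone only on quench (Weinreb ketone synthesis).

Step 5
Reactants: 8 1-[(6S)-6-{[tert-butyl(dimethyl)silyl]oxy}-2-methoxycyclohex-1-en-1-yl]ethan-1-one
Product: 10 tert-butyl{[(1S)-3-methoxy-2-{1-[(trimethylsilyl)oxy]ethenyl}cyclohex-2-en-1-yl]oxy}dimethylsilane, via lithium enolate 9 (not isolated)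
Conditions: LDA, THF, –78 °C; TMSCl, Et3N, –78 → 0 °C; pentane, filtration, no aqueous work-up
Reagents that add atoms: chlorotrimethylsilane, C[Si](C)(C)Cl
Why: Kinetic deprotonation of the acetyl methyl group (the α' site of a β-alkoxy enone) followed by O-silylation is the standard preparation of Danishefsky-type 1-alkoxy-3-silyloxy dienes and leaves the stereocentre untouched.

Step 6
Reactants: 10 tert-butyl{[(1S)-3-methoxy-2-{1-[(trimethylsilyl)oxy]ethenyl}cyclohex-2-en-1-yl]oxy}dimethylsilane; 11 (13Z)-octadec-13-enal
Product: 13 (2RS,5S)-5-{[tert-butyl(dimethyl)silyl]oxy}-2-[(12Z)-heptadec-12-en-1-yl]-2,3,5,6,7,8-hexahydro-4H-chromen-4-one (both C2 epimers), via silylated aldol adduct 12 (not isolated)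
Conditions: 11, Sc(OTf)3 (10 mol%), CH2Cl2, –78 °C, then 10; then CF3CO2H, CH2Cl2, 0 °C; aq NaHCO3
Reagents that add atoms: none
Why: Sc(OTf)3 activates aldehyde 11, and the terminal methylene of the silyl enol ether half of diene 10 (C3) attacks the carbonyl carbon in a Mukaiyama aldol that makes C2–C3, the silyl group passing to the new oxygen to give 12; trifluoroacetic acid then frees that oxygen, which adds to C8a of the β-methoxy enone and expels methanol, making O1–C8a and leaving the C4a=C8a double bond in place. Taken together this is the stepwise variant of the Lewis-acid-catalysed cyclocondensation (hetero-Diels–Alder) of 1-alkoxy-3-silyloxy dienes with aliphatic aldehydes, which rare-earth triflates are known to promote, and the stepwise course is preferred here because the methoxy group sits on the inner (Z) position of a fully substituted diene terminus and disfavours a concerted s-cis approach. The oxygen ring closes as a formal [4+2] annulation whose ring-closing event is a 6-endo-trig oxa-Michael addition–elimination at the ring-fused enol ether carbon. The new C2 stereocentre is under no useful control from the remote C5 silyloxy group, and both epimers are carried on because C2 becomes sp2 in step 7. The step needs regioselectivity, which the push–pull polarisation secures because both oxygen donors make the CH2 terminus the nucleophile and C8a the acceptor; it also needs survival of the allylic C5 silyl ether and the Z-alkene, which is secured by a catalytic Lewis acid at –78 °C, by the change from an acid-labile enol ether to a robust vinylogous ester once C2–C3 has formed, and by the absence of base or alkene-active reagents.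

Step 7
Reactants: 13 (2RS,5S)-5-{[tert-butyl(dimethyl)silyl]oxy}-2-[(12Z)-heptadec-12-en-1-yl]-2,3,5,6,7,8-hexahydro-4H-chromen-4-one
Product: 16 (5S)-5-{[tert-butyl(dimethyl)silyl]oxy}-2-[(12Z)-heptadec-12-en-1-yl]-5,6,7,8-tetrahydro-4H-chromen-4-one, via lithium enolate 14 (not isolated), via silyl dienol ether 15 (not isolated)
Conditions: LiN(SiMe3)2, THF, –78 °C; TMSCl, Et3N, –78 → 0 °C; solvent exchange; Pd(OAc)2 (1.1 equiv), MeCN, rt
Reagents that add atoms: none
Why: Saegusa–Ito oxidation, in which kinetic C3 deprotonation and O-silylation give the dienol silyl ether, divalent palladium forms the C3-bound palladium enolate, and syn β-hydride loss from C2 delivers the 4-pyranone and removes the C2 stereocentre, while the isolated Z-alkene should not be engaged at room temperature in acetonitrile.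

Step 8
Reactants: 16 (5S)-5-{[tert-butyl(dimethyl)silyl]oxy}-2-[(12Z)-heptadec-12-en-1-yl]-5,6,7,8-tetrahydro-4H-chromen-4-one
Product: 17 (5S)-2-[(12Z)-heptadec-12-en-1-yl]-5-hydroxy-5,6,7,8-tetrahydro-4H-chromen-4-one (CNP0118262.1)
Conditions: Bu4NF, AcOH (1:1), THF, 0 °C → rt
Reagents that add atoms: none
Why: Fluoride cleaves the secondary silyl ether through the strong Si–F bond, and acetic acid buffering avoids base-mediated damage to the pyranone and elimination at C5 (standard TBS removal).

**Compound list**

1 | 3-methoxycyclohex-2-en-1-one | COC1=CC(=O)CCC1 | starting material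
2 | 2-iodo-3-methoxycyclohex-2-en-1-one | COC1=C(I)C(=O)CCC1 | intermediate
3 | (1S)-2-iodo-3-methoxycyclohex-2-en-1-ol | IC1=C(OC)CCC[C@@H]1O | intermediate
4 | tert-butyl{[(1S)-2-iodo-3-methoxycyclohex-2-en-1-yl]oxy}dimethylsilane | IC1=C(OC)CCC[C@@H]1O[Si](C)(C)C(C)(C)C | intermediate
5 | N-methoxy-N-methylacetamide | CC(=O)N(C)OC | starting material
6 | {(6S)-6-{[tert-butyl(dimethyl)silyl]oxy}-2-methoxycyclohex-1-en-1-yl}lithium (vinyllithium) | [Li]C1=C(OC)CCC[C@@H]1O[Si](C)(C)C(C)(C)C | intermediate
7 | lithium 1-[(6S)-6-{[tert-butyl(dimethyl)silyl]oxy}-2-methoxycyclohex-1-en-1-yl]-1-[methoxy(methyl)amino]ethan-1-olate (lithium hemiaminal adduct) | CC(O[Li])(N(C)OC)C1=C(OC)CCC[C@@H]1O[Si](C)(C)C(C)(C)C | intermediate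
8 | 1-[(6S)-6-{[tert-butyl(dimethyl)silyl]oxy}-2-methoxycyclohex-1-en-1-yl]ethan-1-one | CC(=O)C1=C(OC)CCC[C@@H]1O[Si](C)(C)C(C)(C)C | intermediate
9 | lithium 1-[(6S)-6-{[tert-butyl(dimethyl)silyl]oxy}-2-methoxycyclohex-1-en-1-yl]ethen-1-olate (lithium enolate) | [Li]OC(=C)C1=C(OC)CCC[C@@H]1O[Si](C)(C)C(C)(C)C | intermediate
10 | tert-butyl{[(1S)-3-methoxy-2-{1-[(trimethylsilyl)oxy]ethenyl}cyclohex-2-en-1-yl]oxy}dimethylsilane | C=C(O[Si](C)(C)C)C1=C(OC)CCC[C@@H]1O[Si](C)(C)C(C)(C)C | intermediate
11 | (13Z)-octadec-13-enal | CCCC/C=C\CCCCCCCCCCCC=O | starting material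
12 | (15Z)-1-[(6S)-6-{[tert-butyl(dimethyl)silyl]oxy}-2-methoxycyclohex-1-en-1-yl]-3-[(trimethylsilyl)oxy]icos-15-en-1-one, both C3 epimers (silylated aldol adduct) | CCCC/C=C\CCCCCCCCCCCC(O[Si](C)(C)C)CC(=O)C1=C(OC)CCC[C@@H]1O[Si](C)(C)C(C)(C)C | intermediate
13 | (2RS,5S)-5-{[tert-butyl(dimethyl)silyl]oxy}-2-[(12Z)-heptadec-12-en-1-yl]-2,3,5,6,7,8-hexahydro-4H-chromen-4-one, both C2 epimers | CCCC/C=C\CCCCCCCCCCCC1CC(=O)C2=C(O1)CCC[C@@H]2O[Si](C)(C)C(C)(C)C | intermediate
14 | lithium (5S)-5-{[tert-butyl(dimethyl)silyl]oxy}-2-[(12Z)-heptadec-12-en-1-yl]-5,6,7,8-tetrahydro-2H-chromen-4-olate, both C2 epimers (lithium enolate) | CCCC/C=C\CCCCCCCCCCCC1C=C(O[Li])C2=C(O1)CCC[C@@H]2O[Si](C)(C)C(C)(C)C | intermediate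
15 | tert-butyl{[(5S)-2-[(12Z)-heptadec-12-en-1-yl]-4-[(trimethylsilyl)oxy]-5,6,7,8-tetrahydro-2H-chromen-5-yl]oxy}dimethylsilane, both C2 epimers (silyl dienol ether) | CCCC/C=C\CCCCCCCCCCCC1C=C(O[Si](C)(C)C)C2=C(O1)CCC[C@@H]2O[Si](C)(C)C(C)(C)C | intermediate
16 | (5S)-5-{[tert-butyl(dimethyl)silyl]oxy}-2-[(12Z)-heptadec-12-en-1-yl]-5,6,7,8-tetrahydro-4H-chromen-4-one | CCCC/C=C\CCCCCCCCCCCc1cc(=O)c2c(o1)CCC[C@@H]2O[Si](C)(C)C(C)(C)C | intermediate
17 | (5S)-2-[(12Z)-heptadec-12-en-1-yl]-5-hydroxy-5,6,7,8-tetrahydro-4H-chromen-4-one | CCCC/C=C\CCCCCCCCCCCc1cc(=O)c2c(o1)CCC[C@@H]2O | target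

**Totals and risks**

Total step count: 8. Longest linear sequence: 8 steps, from 1 to 17; compounds 5 and 11 enter as purchased materials.

Steps most likely to fail:

1. Step 2. The hydride delivery to the electron-rich vinylogous ester carbonyl may discriminate the two faces incompletely, and the 3-alkoxy allylic carbinol may ionise (loss of the hydroxyl with transposition) during reduction or work-up. The fallback replaces catalytic asymmetric reduction by resolution. It sets out from 2, which would be reduced with i-Bu2AlH in toluene at –78 °C (Rochelle salt work-up) to racemic 2-iodo-3-methoxycyclohex-2-en-1-ol F1. Kinetic resolution with Burkholderia cepacia lipase and vinyl acetate in tert-butyl methyl ether should then acetylate the (R)-alcohol, as expected from the empirical rule for lipase acylation of secondary alcohols, to give (1R)-2-iodo-3-methoxycyclohex-2-en-1-yl acetate F2 and leave the (S)-alcohol. Separation on triethylamine-deactivated silica brings the sequence back to the route at 3.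

2. Step 6. Lewis-acid ionisation of the allylic silyloxy group or protodesilylation of the electron-rich diene may outrun C–C bond formation, and dehydration of the aldol may compete with ring closure. The fallback is a directed lithium aldol without Lewis acid or silyl dienol ether. It sets out from 8, which would be deprotonated with LDA in THF at –78 °C and treated with aldehyde 11 to give (15Z)-1-[(6S)-6-{[tert-butyl(dimethyl)silyl]oxy}-2-methoxycyclohex-1-en-1-yl]-3-hydroxyicos-15-en-1-one F3 as both C3 epimers. Trifluoroacetic acid in CH2Cl2 at 0 °C should then close the oxygen ring by the same addition–elimination at C8a with loss of methanol, and the sequence comes back to the route at 13.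

3. Step 7. The C3 enolate may open the oxygen ring by β-elimination of the ring oxygen, deprotonation may occur at C8 instead of C3, or palladium hydride may isomerise the Z-alkene. The fallback adjusts the oxidation level before ring closure, so no enolate of the dihydropyranone and no palladium is needed. It sets out from 12, which would be isolated by quenching the first stage of step 6 with aqueous NaHCO3 in place of trifluoroacetic acid. Desilylation with AcOH in aqueous THF gives the hydroxy ketone F3 described under step 6. Dess–Martin periodinane (NaHCO3, CH2Cl2) would oxidise it to (15Z)-1-[(6S)-6-{[tert-butyl(dimethyl)silyl]oxy}-2-methoxycyclohex-1-en-1-yl]icos-15-ene-1,3-dione F4. Trifluoroacetic acid in CH2Cl2 would then cyclise the enol oxygen onto C8a with loss of methanol, and the sequence comes back to the route at 16.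

**Further compounds**

F1 | step 2 | rac-2-iodo-3-methoxycyclohex-2-en-1-ol | COC1=C(I)C(O)CCC1
F2 | step 2 | (1R)-2-iodo-3-methoxycyclohex-2-en-1-yl acetate | IC1=C(OC)CCC[C@H]1OC(C)=O
F3 | step 6 | (15Z)-1-[(6S)-6-{[tert-butyl(dimethyl)silyl]oxy}-2-methoxycyclohex-1-en-1-yl]-3-hydroxyicos-15-en-1-one, both C3 epimers | CCCC/C=C\CCCCCCCCCCCC(O)CC(=O)C1=C(OC)CCC[C@@H]1O[Si](C)(C)C(C)(C)C
F4 | step 7 | (15Z)-1-[(6S)-6-{[tert-butyl(dimethyl)silyl]oxy}-2-methoxycyclohex-1-en-1-yl]icos-15-ene-1,3-dione | CCCC/C=C\CCCCCCCCCCCC(=O)CC(=O)C1=C(OC)CCC[C@@H]1O[Si](C)(C)C(C)(C)C
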